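## Structural features

The target is a sesquilignan made of three guaiacyl (4-oxy-3-methoxyphenyl) rings. Rings B and C sit exo at C7 and C7' of a cis-fused 3,7-dioxabicyclo[3.3.0]octane (furofuran). Its four contiguous stereocentres are (7R,8S,8'S,7'R), the C2-symmetric core of (−)-pinoresinol (C7–C9 on the ring B half, primed atoms on the ring C half). The ring B oxygen O4' is bonded to C8'' of an arylglycerol chain, ring A–C7''H(OH)–C8''H(O4')–C9''H2OH. The two adjacent centres are (7''R,8''S), the erythro (anti) arrangement; at the ester stage the same arrangement is (2R,3R) because the priorities at C8'' change. The descriptors of the key-step precursor, the key-step product and the target were rederived atom by atom and are mutually consistent. Fragile elements are the two benzylic ether C–O bonds of the furofuran (acid ionization with epimerization at C7 or C7', hydrogenolysis), the p-oxybenzylic alcohol at C7'' (quinone methide formation, retro-aldol at the ester stage) and the free phenols. The real difficulty is twofold: the two core phenols are equivalent by symmetry yet only O4' may be etherified, and the acyclic erythro pair lies six or more bonds from any other stereocentre, so the core cannot control it. The key step exploits the fact that C8'' carries three different groups, O4' of ring B, the carbinol carbon C7'' on ring A, and C9'', which correspond to a phenol, an aldehyde and the carbene carbon of a diazoacetate.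

## Logic of the disconnections

19 to 18: the O–Si bond on ring C is cut. The ring C phenol must stay masked until ring B has reacted, and a bulky silyl ether is inert to carbenoids and hydride. Nothing is gained in skeleton, but 18 has only one masked group left. The forward step must use buffered fluoride so that neither the benzylic ethers nor C7'' suffer.

18 to 17: the C9'' alcohol is traced to an ethyl ester and the ring A phenol to its acetate. The ester is what a diazoacetate delivers, and the acetate activates the aldehyde partner; one hydride reagent undoes both. The forward reduction must be faster than retro-aldol cleavage of C7''–C8''.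

17 to 13, 14 and 15: the C8''–O4' and C7''–C8'' bonds are cut together. This removes the whole side chain with both of its stereocentres in one operation and leaves the symmetric core with a single free phenol plus two commercial reagents. The forward step must trap the oxonium ylide with 15 before proton transfer, and a chiral acid must set the erythro relation and the absolute sense. For that reason 13 may carry only one O–H.

13 to 12: the O–allyl bond on ring B is restored. Rings B and C must be told apart without a statistical step, and an allyl and a silyl ether are orthogonal. The allyl group cannot stay for the carbenoid step (cyclopropanation, ylide rearrangement), so it must leave under neutral zerovalent palladium conditions.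

12 to 10: the C7–O and C7'–O bonds of both tetrahydrofurans are cut. Benzylic C–O bonds para to an oxygen substituent form readily by ionization, so the bicycle simplifies to an acyclic tetrol in which only C8 and C8' need a defined configuration. The forward closure must place both aryl groups exo under kinetic control and must not re-ionize the product.

10 to 9: the two primary alcohols C9 and C9' are reconnected as a γ-lactone. The lactone supplies an enolizable position and a ring that relays C8' to C8. The forward reduction must not epimerize or fragment the β-hydroxy lactone.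

9 to 6 and 7: the C7–C8 bond is cut as an aldol α to the lactone carbonyl. The ring B unit then arrives as a separate, already differentiated aldehyde. The enolate must react trans to the C8' substituent, and the free hydroxyl of 6 must not open the lactone before enolization.

6 to 2 and 3: the C7'–C8' bond (aldol) and the lactone acyl C–O bond are cut. Both components are simple, and the only stereocentre that has to survive, C8', is set by an amine catalyst. The catalyst must select one enamine face and must cope with an electron-rich aldehyde.

2 and 7 to 1: O–Si and O–allyl bonds are cut, so both aryl units come from one cheap phenolic aldehyde.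

## Other disconnections considered

Alternative 1: The cut is the C8–C8' bond of the core, formed in the forward sense by a Wolff ring contraction. The diazo ketone A1, a 2-aryl-3-diazotetrahydropyran-4-one with the silylated ring C carbinol at C5, is photolysed in an alcoholic solvent; C8' migrates from the carbonyl carbon C9 to the carbene carbon C8 and the ketene is trapped as the tetrahydrofuran methyl ester A2.
- In its favour: ring contraction of cyclic α-diazo ketones is an established reaction, so on mechanistic precedent it is better than step 8. The migrating carbon keeps its configuration, and rings B and C are differentiated (allyl and benzyl), which is the equal of the chosen design.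
- Against it here: A1 needs an enantioselective pyranone synthesis followed by diazo transfer next to a benzylic ether carbon. Base can open such β-alkoxy ketones by retro-oxa-Michael reaction, and a 1,2-hydride shift from C7 can compete with migration in the carbene.
- Comparison: the alternative addresses only the core. After A2 there remain ester reduction, desilylation, the second ring closure and deallylation before the side chain can be attached. Structurally it would replace steps 2 to 6, not step 8, and in step count it is clearly longer. Its benzyl ether on ring C would call for hydrogenolysis next to benzylic ethers at the end.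

Alternative 2: The cut is both benzylic C–O bonds of the core with the C7–C7' bond re-formed, which turns the dibenzyl ether A4 into the all-trans cyclobutane diol A3. In the forward sense the anode removes one electron from a dialkoxyaryl ring, the doubly benzylic C7–C7' bond breaks, and the two hydroxymethyl groups capture C7 and C7' in two 5-membered ring closures.
- In its favour: the C8–C8' bond and its trans relation would come from a [2+2] dimerization, and the core would be reached in about four or five operations. On step economy for the core alone this alternative is the better one. The capture of benzylic cations by hydroxymethyl groups follows the same logic as step 6.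
- Against it here: A3 must be a single enantiomer of the one isomer with trans hydroxymethyl groups, which alkene dimerization does not normally deliver. Cycloreversion to two alkenes is the usual fate of such radical cations, and the electron-rich product can be oxidized further.
- Comparison: A4 carries two identical benzyl ethers, so the desymmetrization that the chosen plan avoids comes back, together with hydrogenolysis beside benzylic ethers. The step is unprecedented, so it would add a second untested step to a synthesis that already has one for the side chain.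

Alternative 3: The cuts are C7–C8 and C8'–C7'. The lithiated dithiane A6 adds to the β-carbon of the menthyloxybutenolide A5 trans to the auxiliary, and the enolate is trapped by benzylvanillin A7 to give the trans,trans lactone A8.
- In its favour: tandem conjugate addition and aldol on 5-alkoxybutenolides is well-established chemistry, so on mechanistic security this alternative is better than step 8 and at least the equal of steps 2 and 4. It sets C8 and C8' trans in one flask under auxiliary control, and the two rings are differentiated without a statistical step, as in the chosen plan.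
- Against it here: the (−) core needs the (+)-menthyl series of the auxiliary, as drawn in A8. After A8 come dithiane hydrolysis with thiophilic reagents in the presence of an allyl ether, ketone reduction, reduction of the lactone acetal, ring closure and deallylation.
- Comparison: together with the preparation of A5 and A6 this is about ten operations to the free ring B phenol, against seven in the chosen plan. The side chain is still to be made, and the ring C benzyl ether would again have to be removed by hydrogenolysis next to benzylic ethers.

Key step: step 8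

The enantiomer of the phosphoric acid that leads to the (2R,3R) ester 17 is used in step 8.

## Steps

Step 1
Reactants: 1 vanillin
Product: 2 3-methoxy-4-(triisopropylsilyloxy)benzaldehyde
Conditions: iPr3SiCl, imidazole, DMF, 0 °C to rt
Reagents that add atoms: chlorotriisopropylsilane, CC(C)[Si](Cl)(C(C)C)C(C)C
Why: Silyl ether formation at the only hydroxyl; the bulky triisopropylsilyl group should survive amide base, hydride and mild acid and becomes the ring C mask of the key step.

Step 2
Reactants: 2 3-methoxy-4-(triisopropylsilyloxy)benzaldehyde; 3 methyl 4-oxobutanoate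
Product: 6 (4S)-4-{(S)-hydroxy[3-methoxy-4-(triisopropylsilyloxy)phenyl]methyl}dihydrofuran-2(3H)-one, via anti aldol aldehyde 4 (not isolated), via diol ester 5 (not isolated)
Conditions: D-proline (30 mol %), DMF, 4 °C, slow addition of 3; then MeOH, NaBH4, 0 °C; 1 M HCl work-up
Reagents that add atoms: none
Why: Enamine-catalysed direct cross-aldol (proline aldol): the enamine of 3 formed with D-proline should attack the aldehyde face fixed by the carboxylic acid hydrogen bond, giving the anti adduct 4 and setting C8' (S in 6). NaBH4 then reduces the formyl group and the primary alcohol of 5 lactonizes onto the methyl ester; the C7' configuration formed here is erased in step 6.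

Step 3
Reactants: 1 vanillin
Product: 7 4-(allyloxy)-3-methoxybenzaldehyde
Conditions: allyl bromide, K2CO3, acetone, reflux
Reagents that add atoms: allyl bromide, C=CCBr
Why: Williamson ether synthesis; the allyl ether is inert to base and hydride and can later be removed by zerovalent palladium without touching silyl or benzylic ethers.

Step 4
Reactants: 6 (4S)-4-{(S)-hydroxy[3-methoxy-4-(triisopropylsilyloxy)phenyl]methyl}dihydrofuran-2(3H)-one; 7 4-(allyloxy)-3-methoxybenzaldehyde
Product: 9 (3R,4S)-3-{[4-(allyloxy)-3-methoxyphenyl](hydroxy)methyl}-4-{(S)-hydroxy[3-methoxy-4-(triisopropylsilyloxy)phenyl]methyl}dihydrofuran-2(3H)-one (C7 epimers), via dilithium alkoxide enolate 8 (not isolated)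
Conditions: LiN(iPr)2 (2.2 equiv), THF, −78 °C, inverse addition of 6; then 7, −78 °C; AcOH quench at −78 °C
Reagents that add atoms: none
Why: Aldol addition of a γ-butyrolactone enolate: in 8 the face anti to the C4 substituent is open, so the new bond at C8 should form trans (3R,4S). The configuration of the new carbinol C7 is not controlled and need not be; inverse addition at −78 °C is meant to enolize before the alkoxide can attack the lactone.

Step 5
Reactants: 9 (3R,4S)-3-{[4-(allyloxy)-3-methoxyphenyl](hydroxy)methyl}-4-{(S)-hydroxy[3-methoxy-4-(triisopropylsilyloxy)phenyl]methyl}dihydrofuran-2(3H)-one (C7 epimers)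
Product: 10 (2S,3S)-2-{[4-(allyloxy)-3-methoxyphenyl](hydroxy)methyl}-3-{(S)-hydroxy[3-methoxy-4-(triisopropylsilyloxy)phenyl]methyl}butane-1,4-diol (C7 epimers)
Conditions: LiAlH4, THF, 0 °C to rt; H2O, aq. NaOH work-up
Reagents that add atoms: none
Why: LiAlH4 reduction of a lactone to the 1,4-diol; C8 and C8' can no longer epimerize once the carbonyl is gone, and the aryl silyl and allyl ethers should be stable to the hydride at this temperature.

Step 6
Reactants: 10 (2S,3S)-2-{[4-(allyloxy)-3-methoxyphenyl](hydroxy)methyl}-3-{(S)-hydroxy[3-methoxy-4-(triisopropylsilyloxy)phenyl]methyl}butane-1,4-diol (C7 epimers)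
Product: 12 (1R,3aS,4R,6aS)-1-[4-(allyloxy)-3-methoxyphenyl]-4-[3-methoxy-4-(triisopropylsilyloxy)phenyl]tetrahydro-1H,3H-furo[3,4-c]furan, via monocyclic tetrahydrofuran diol 11 (not isolated)
Conditions: camphorsulfonic acid (10 mol %), CH2Cl2 (0.01 M), 0 °C
Reagents that add atoms: none
Why: Acid-catalysed SN1 cyclodehydration: each 4-oxygenated benzylic alcohol ionizes to a quinone-methide-like cation that is captured by the primary hydroxyl on the far carbon (C9'–OH at C7, C9–OH at C7') in two 5-membered ring closures. The aryl group should end up trans to the neighbouring ring carbon (kinetic preference for the 2,3-trans tetrahydrofuran), which makes C7 and C7' both R whatever their configuration in 10; the cis ring fusion is dictated by C8 and C8'. Catalytic acid, 0 °C and high dilution are chosen to stay below the threshold for re-ionization of 12.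

Step 7
Reactants: 12 (1R,3aS,4R,6aS)-1-[4-(allyloxy)-3-methoxyphenyl]-4-[3-methoxy-4-(triisopropylsilyloxy)phenyl]tetrahydro-1H,3H-furo[3,4-c]furan
Product: 13 2-methoxy-4-{(1R,3aS,4R,6aS)-4-[3-methoxy-4-(triisopropylsilyloxy)phenyl]tetrahydro-1H,3H-furo[3,4-c]furan-1-yl}phenol
Conditions: Pd(PPh3)4 (5 mol %), morpholine, THF, rt
Reagents that add atoms: none
Why: Tsuji–Trost-type allyl transfer: zerovalent palladium ionizes the aryl allyl ether to a π-allyl complex and the phenoxide, and morpholine takes up the allyl group; the neutral conditions should leave the silyl ether and the benzylic ethers untouched.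

Step 8
Reactants: 13 2-methoxy-4-{(1R,3aS,4R,6aS)-4-[3-methoxy-4-(triisopropylsilyloxy)phenyl]tetrahydro-1H,3H-furo[3,4-c]furan-1-yl}phenol; 14 ethyl diazoacetate; 15 vanillin acetate
Product: 17 ethyl (2R,3R)-3-(4-acetoxy-3-methoxyphenyl)-3-hydroxy-2-(2-methoxy-4-{(1R,3aS,4R,6aS)-4-[3-methoxy-4-(triisopropylsilyloxy)phenyl]tetrahydro-1H,3H-furo[3,4-c]furan-1-yl}phenoxy)propanoate, via aryloxyacetate enol 16 (not isolated)
Conditions: Rh2(OAc)4 (2 mol %), 3,3'-bis(2,4,6-triisopropylphenyl)-1,1'-binaphthyl-2,2'-diyl hydrogen phosphate (10 mol %, whichever enantiomer gives (2R,3R)-17), 15 (3 equiv), 4 Å MS, CH2Cl2, 0 °C, 14 (1.5 equiv) by syringe pump over 6 h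
Reagents that add atoms: none
Why: Proposed new method: divalent rhodium (Rh2(OAc)4) should turn 14 into an electrophilic carbenoid that the only free O–H of 13, the ring B phenol, attacks to give a protic oxonium ylide, which is in effect the rhodium-associated form of the aryloxyacetate enol 16. The phosphoric acid is meant to bind this enol through its phosphoryl oxygen and aldehyde 15 through its acidic proton, so that C7''–C8'' bond formation overtakes the 1,2-proton shift and the C8''–O4' and C7''–C8'' bonds form in one flask; no ring closes. The closest established reaction type is the Rh2(OAc)4 and chiral Brønsted acid co-catalysed three-component coupling of diazo esters with alcohols or water and imines or activated aldehydes through trapped oxonium ylides; new here are the phenol as ylide donor, the acceptor-only diazo ester and a benzaldehyde of only moderate electrophilicity. Both new stereocentres are under catalyst control: C8'' by the enol face exposed in the hydrogen-bonded assembly and C7'' by the aldehyde face left open by the 2,4,6-triisopropylphenyl groups. The anti (erythro) relation should follow from an open transition state that keeps the aryloxy group and the aldehyde aryl apart. The core stereocentres lie six or more bonds from the reacting oxygen and should not interfere, so the acid enantiomer decides the sense. The step needs chemoselectivity for O–H attack over attack at arene carbons, ether oxygens or the aldehyde oxygen, which the single free phenol, the silyl cap on ring C, the low stationary concentration of 14, the sieves (no water as a competing donor) and the excess of 15 are meant to secure. The acetoxy group raises the electrophilicity of 15, and the weak acid at 0 °C should spare the benzylic ethers.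

Step 9
Reactants: 17 ethyl (2R,3R)-3-(4-acetoxy-3-methoxyphenyl)-3-hydroxy-2-(2-methoxy-4-{(1R,3aS,4R,6aS)-4-[3-methoxy-4-(triisopropylsilyloxy)phenyl]tetrahydro-1H,3H-furo[3,4-c]furan-1-yl}phenoxy)propanoate
Product: 18 (1R,2S)-1-(4-hydroxy-3-methoxyphenyl)-2-(2-methoxy-4-{(1R,3aS,4R,6aS)-4-[3-methoxy-4-(triisopropylsilyloxy)phenyl]tetrahydro-1H,3H-furo[3,4-c]furan-1-yl}phenoxy)propane-1,3-diol
Conditions: LiBH4 (5 equiv), THF, 0 °C to rt; aq. NH4Cl
Reagents that add atoms: none
Why: Hydride reduction of an α-aryloxy ester to the primary alcohol and reductive cleavage of the aryl acetate in the same flask; no stereocentre is touched (C8'' becomes S only by a priority change). Starting cold is meant to consume the ester before the C7'' alkoxide can undergo retro-aldol cleavage.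

Step 10
Reactants: 18 (1R,2S)-1-(4-hydroxy-3-methoxyphenyl)-2-(2-methoxy-4-{(1R,3aS,4R,6aS)-4-[3-methoxy-4-(triisopropylsilyloxy)phenyl]tetrahydro-1H,3H-furo[3,4-c]furan-1-yl}phenoxy)propane-1,3-diol
Product: 19 (1R,2S)-1-(4-hydroxy-3-methoxyphenyl)-2-{4-[(1R,3aS,4R,6aS)-4-(4-hydroxy-3-methoxyphenyl)tetrahydro-1H,3H-furo[3,4-c]furan-1-yl]-2-methoxyphenoxy}propane-1,3-diol
Conditions: Bu4NF (1.2 equiv), AcOH (1.2 equiv), THF, 0 °C
Reagents that add atoms: none
Why: Fluoride-induced cleavage of the aryl silyl ether; acetic acid buffers the phenoxide so that neither quinone methide formation at C7'' nor base damage to the benzylic ethers should set in.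

## Compound list

1 | vanillin | COc1cc(C=O)ccc1O | starting material
2 | 3-methoxy-4-(triisopropylsilyloxy)benzaldehyde | COc1cc(C=O)ccc1O[Si](C(C)C)(C(C)C)C(C)C | intermediate
3 | methyl 4-oxobutanoate | COC(=O)CCC=O | starting material
4 | methyl (3R,4S)-3-formyl-4-hydroxy-4-[3-methoxy-4-(triisopropylsilyloxy)phenyl]butanoate | COC(=O)C[C@@H](C=O)[C@H](O)c1ccc(O[Si](C(C)C)(C(C)C)C(C)C)c(OC)c1 | intermediate (not isolated)
5 | methyl (3S,4S)-4-hydroxy-3-(hydroxymethyl)-4-[3-methoxy-4-(triisopropylsilyloxy)phenyl]butanoate | COC(=O)C[C@@H](CO)[C@H](O)c1ccc(O[Si](C(C)C)(C(C)C)C(C)C)c(OC)c1 | intermediate (not isolated)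
6 | (4S)-4-{(S)-hydroxy[3-methoxy-4-(triisopropylsilyloxy)phenyl]methyl}dihydrofuran-2(3H)-one | O=C1C[C@H]([C@H](O)c2ccc(O[Si](C(C)C)(C(C)C)C(C)C)c(OC)c2)CO1 | intermediate
7 | 4-(allyloxy)-3-methoxybenzaldehyde | C=CCOc1ccc(C=O)cc1OC | intermediate
8 | dilithium alkoxide enolate of 6 | [Li+].[Li+].[O-]C1=C[C@H]([C@H]([O-])c2ccc(O[Si](C(C)C)(C(C)C)C(C)C)c(OC)c2)CO1 | intermediate (not isolated)
9 | (3R,4S)-3-{[4-(allyloxy)-3-methoxyphenyl](hydroxy)methyl}-4-{(S)-hydroxy[3-methoxy-4-(triisopropylsilyloxy)phenyl]methyl}dihydrofuran-2(3H)-one, both epimers at the new carbinol carbon C7 | O=C1[C@@H](C(O)c2ccc(OCC=C)c(OC)c2)[C@H]([C@H](O)c3ccc(O[Si](C(C)C)(C(C)C)C(C)C)c(OC)c3)CO1 | intermediate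
10 | (2S,3S)-2-{[4-(allyloxy)-3-methoxyphenyl](hydroxy)methyl}-3-{(S)-hydroxy[3-methoxy-4-(triisopropylsilyloxy)phenyl]methyl}butane-1,4-diol, both C7 epimers | C=CCOc1ccc(cc1OC)C(O)[C@H](CO)[C@@H](CO)[C@H](O)c2ccc(O[Si](C(C)C)(C(C)C)C(C)C)c(OC)c2 | intermediate
11 | [(2R,3S,4S)-4-{[4-(allyloxy)-3-methoxyphenyl](hydroxy)methyl}-2-[3-methoxy-4-(triisopropylsilyloxy)phenyl]tetrahydrofuran-3-yl]methanol (ring C side closed first; the isomer closed first at the ring B side reacts on in the same way) | OC[C@H]1[C@H](c2ccc(O[Si](C(C)C)(C(C)C)C(C)C)c(OC)c2)OC[C@H]1C(O)c3ccc(OCC=C)c(OC)c3 | intermediate (not isolated)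
12 | (1R,3aS,4R,6aS)-1-[4-(allyloxy)-3-methoxyphenyl]-4-[3-methoxy-4-(triisopropylsilyloxy)phenyl]tetrahydro-1H,3H-furo[3,4-c]furan ((−)-pinoresinol, ring B allyl ether, ring C silyl ether) | C=CCOc1ccc(cc1OC)[C@@H]2OC[C@@H]3[C@H]2CO[C@H]3c4ccc(O[Si](C(C)C)(C(C)C)C(C)C)c(OC)c4 | intermediate
13 | 2-methoxy-4-{(1R,3aS,4R,6aS)-4-[3-methoxy-4-(triisopropylsilyloxy)phenyl]tetrahydro-1H,3H-furo[3,4-c]furan-1-yl}phenol ((−)-pinoresinol ring C triisopropylsilyl ether) | COc1cc(ccc1O)[C@@H]2OC[C@@H]3[C@H]2CO[C@H]3c4ccc(O[Si](C(C)C)(C(C)C)C(C)C)c(OC)c4 | intermediate (precursor of the key step)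
14 | ethyl diazoacetate | CCOC(=O)C=[N+]=[N-] | starting material
15 | vanillin acetate (4-formyl-2-methoxyphenyl acetate) | COc1cc(C=O)ccc1OC(C)=O | starting material
16 | enol of the ring B aryloxyacetate (1-ethoxy-2-aryloxyethen-1-ol; aryl = ring B of 13; alkene geometry not defined) | CCOC(O)=COc1ccc(cc1OC)[C@@H]2OC[C@@H]3[C@H]2CO[C@H]3c4ccc(O[Si](C(C)C)(C(C)C)C(C)C)c(OC)c4 | intermediate (not isolated)
17 | ethyl (2R,3R)-3-(4-acetoxy-3-methoxyphenyl)-3-hydroxy-2-(2-methoxy-4-{(1R,3aS,4R,6aS)-4-[3-methoxy-4-(triisopropylsilyloxy)phenyl]tetrahydro-1H,3H-furo[3,4-c]furan-1-yl}phenoxy)propanoate (erythro) | COc1cc([C@@H](O)[C@H](C(=O)OCC)Oc2ccc([C@@H]3OC[C@@H]4[C@H]3CO[C@H]4c5ccc(O[Si](C(C)C)(C(C)C)C(C)C)c(OC)c5)cc2OC)ccc1OC(C)=O | intermediate (product of the key step)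
18 | (1R,2S)-1-(4-hydroxy-3-methoxyphenyl)-2-(2-methoxy-4-{(1R,3aS,4R,6aS)-4-[3-methoxy-4-(triisopropylsilyloxy)phenyl]tetrahydro-1H,3H-furo[3,4-c]furan-1-yl}phenoxy)propane-1,3-diol | COc1cc([C@@H](O)[C@H](CO)Oc2ccc([C@@H]3OC[C@@H]4[C@H]3CO[C@H]4c5ccc(O[Si](C(C)C)(C(C)C)C(C)C)c(OC)c5)cc2OC)ccc1O | intermediate
19 | (1R,2S)-1-(4-hydroxy-3-methoxyphenyl)-2-{4-[(1R,3aS,4R,6aS)-4-(4-hydroxy-3-methoxyphenyl)tetrahydro-1H,3H-furo[3,4-c]furan-1-yl]-2-methoxyphenoxy}propane-1,3-diol | COc1cc([C@@H](O)[C@H](CO)Oc2ccc([C@@H]3OC[C@@H]4[C@H]3CO[C@H]4c3ccc(O)c(OC)c3)cc2OC)ccc1O | target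

## Step count and least certain steps

Total: 10 steps. Longest linear sequence: 9 steps (1, 2, 4, 5, 6, 7, 8, 9, 10); step 3 is a one-step branch.

Step 8 (key step, proposed new method).
- What may go wrong: proton transfer within the oxonium ylide may outrun capture by the aldehyde, so that only O–H insertion occurs. The phenol-derived ylide is more acidic than the alcohol-derived ylides for which trapping is established, and 15 is a weaker electrophile than the usual acceptors. Further risks are weak facial discrimination by the acid, carbenoid attack on the C7'' hydroxyl of the product at high conversion, and acid-induced epimerization of the benzylic ethers.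
- Fallback, from 13 back to 17: 13 is O-alkylated with ethyl bromoacetate (K2CO3, acetone, reflux) to the aryloxyacetate F1. This is deprotonated (LiN(iPr)2, THF, −78 °C) to the lithium enolate F2, which is added to 15 and quenched cold. This two-step enolate aldol is standard for arylglycerol β-aryl ethers and favours the erythro isomer, but it has no facial control, so 17 would have to be separated from its (2S,3S) diastereomer by chromatography.

Step 6.
- What may go wrong: loss of exo selectivity, either through a small kinetic preference at the second ring closure or through re-ionization and equilibration of the product; Friedel–Crafts closure of a benzylic cation onto the other arene is a further risk.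
- Fallback, from 9 back to 12: the rings are closed one at a time. Acid (camphorsulfonic acid, CH2Cl2, rt) should bring about translactonization to the ring C benzylic oxygen and capture of the C7 cation by the freed C9' hydroxyl, giving the bicyclic lactone F3. At that rigid stage the configuration at each benzylic carbon can be checked, and epimers can be separated or equilibrated towards the exo-aryl lactone. LiAlH4 then gives the diol F4, whose primary hydroxyl is sulfonylated (MeSO2Cl, pyridine, 0 °C to rt) to the methanesulfonate F5; this is displaced at the primary carbon by the benzylic hydroxyl with retention at C7'.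

Step 2.
- What may go wrong: slow enamine addition to an electron-rich aldehyde, so that self-condensation of 3 dominates and conversion stays low.
- Fallback, from 2 back to 6: (S)-4-benzyloxazolidin-2-one is N-acylated with methyl 4-chloro-4-oxobutanoate (n-BuLi, THF, −78 °C) to the imide F6. The MgCl2-catalysed anti-aldol of F6 with 2 (MgCl2, Et3N, Me3SiCl, EtOAc, rt) should give the O-silylated adduct F7, with attack on the chelated enolate face opposite to the benzyl group. NaBH4 in THF–H2O removes the auxiliary to give the primary alcohol F8, and acidic work-up takes off the silyl group to give 5, which lactonizes to 6.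

Step 4.
- What may go wrong: translactonization by the benzylic alkoxide before enolization, which would move the lactone to the other oxygen and reverse the facial bias at C8; retro-aldol loss of the new bond on warming.
- Fallback, from 6 back to 9: the hydroxyl is first protected (Et3SiCl, imidazole, CH2Cl2) as the triethylsilyl ether F9. One equivalent of LiN(iPr)2 gives the lithium enolate F10, which adds 7 to give the adduct F11. AcOH–THF–H2O at rt removes the silyl group, leaving the aryl triisopropylsilyl ether in place.

## Further compounds

F1 | step 8 | ethyl 2-(2-methoxy-4-{(1R,3aS,4R,6aS)-4-[3-methoxy-4-(triisopropylsilyloxy)phenyl]tetrahydro-1H,3H-furo[3,4-c]furan-1-yl}phenoxy)acetate | CCOC(=O)COc1ccc(cc1OC)[C@@H]2OC[C@@H]3[C@H]2CO[C@H]3c4ccc(O[Si](C(C)C)(C(C)C)C(C)C)c(OC)c4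
F2 | step 8 | lithium enolate of F1 | [Li+].CCOC([O-])=COc1ccc(cc1OC)[C@@H]2OC[C@@H]3[C@H]2CO[C@H]3c4ccc(O[Si](C(C)C)(C(C)C)C(C)C)c(OC)c4
F3 | step 6 | (3R,3aS,6R,6aR)-6-[4-(allyloxy)-3-methoxyphenyl]-3-[3-methoxy-4-(triisopropylsilyloxy)phenyl]tetrahydro-1H,3H-furo[3,4-c]furan-1-one | C=CCOc1ccc(cc1OC)[C@@H]2OC[C@@H]3[C@H]2C(=O)O[C@H]3c4ccc(O[Si](C(C)C)(C(C)C)C(C)C)c(OC)c4
F4 | step 6 | (R)-{(3S,4S,5R)-5-[4-(allyloxy)-3-methoxyphenyl]-4-(hydroxymethyl)tetrahydrofuran-3-yl}[3-methoxy-4-(triisopropylsilyloxy)phenyl]methanol | C=CCOc1ccc(cc1OC)[C@@H]2OC[C@@H]([C@@H](O)c3ccc(O[Si](C(C)C)(C(C)C)C(C)C)c(OC)c3)[C@H]2CO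
F5 | step 6 | primary methanesulfonate of F4 | C=CCOc1ccc(cc1OC)[C@@H]2OC[C@@H]([C@@H](O)c3ccc(O[Si](C(C)C)(C(C)C)C(C)C)c(OC)c3)[C@H]2COS(C)(=O)=O
F6 | step 2 | (S)-4-benzyl-3-(4-methoxy-4-oxobutanoyl)oxazolidin-2-one | COC(=O)CCC(=O)N1[C@@H](Cc2ccccc2)COC1=O
F7 | step 2 | methyl (3R,4S)-3-{[(S)-4-benzyl-2-oxooxazolidin-3-yl]carbonyl}-4-[3-methoxy-4-(triisopropylsilyloxy)phenyl]-4-(trimethylsilyloxy)butanoate | COC(=O)C[C@@H](C(=O)N1[C@@H](Cc2ccccc2)COC1=O)[C@H](O[Si](C)(C)C)c3ccc(O[Si](C(C)C)(C(C)C)C(C)C)c(OC)c3
F8 | step 2 | methyl (3S,4S)-3-(hydroxymethyl)-4-[3-methoxy-4-(triisopropylsilyloxy)phenyl]-4-(trimethylsilyloxy)butanoate | COC(=O)C[C@@H](CO)[C@H](O[Si](C)(C)C)c1ccc(O[Si](C(C)C)(C(C)C)C(C)C)c(OC)c1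
F9 | step 4 | (4S)-4-{(S)-[3-methoxy-4-(triisopropylsilyloxy)phenyl](triethylsilyloxy)methyl}dihydrofuran-2(3H)-one | O=C1C[C@H]([C@H](O[Si](CC)(CC)CC)c2ccc(O[Si](C(C)C)(C(C)C)C(C)C)c(OC)c2)CO1
F10 | step 4 | lithium enolate of F9 | [Li+].[O-]C1=C[C@H]([C@H](O[Si](CC)(CC)CC)c2ccc(O[Si](C(C)C)(C(C)C)C(C)C)c(OC)c2)CO1
F11 | step 4 | (3R,4S)-3-{[4-(allyloxy)-3-methoxyphenyl](hydroxy)methyl}-4-{(S)-[3-methoxy-4-(triisopropylsilyloxy)phenyl](triethylsilyloxy)methyl}dihydrofuran-2(3H)-one, both C7 epimers | O=C1[C@@H](C(O)c2ccc(OCC=C)c(OC)c2)[C@H]([C@H](O[Si](CC)(CC)CC)c3ccc(O[Si](C(C)C)(C(C)C)C(C)C)c(OC)c3)CO1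
A1 | alternative 1 | (2S,5S)-2-[4-(allyloxy)-3-methoxyphenyl]-5-[(R)-(4-benzyloxy-3-methoxyphenyl)(tert-butyldimethylsilyloxy)methyl]-3-diazotetrahydro-4H-pyran-4-one | COc1cc(ccc1OCC=C)[C@@H]2OC[C@@H]([C@@H](O[Si](C)(C)C(C)(C)C)c3ccc(OCc4ccccc4)c(OC)c3)C(=O)C2=[N+]=[N-]
A2 | alternative 1 | methyl (2R,3R,4S)-2-[4-(allyloxy)-3-methoxyphenyl]-4-[(R)-(4-benzyloxy-3-methoxyphenyl)(tert-butyldimethylsilyloxy)methyl]tetrahydrofuran-3-carboxylate | COc1cc(ccc1OCC=C)[C@@H]2OC[C@@H]([C@@H](O[Si](C)(C)C(C)(C)C)c3ccc(OCc4ccccc4)c(OC)c3)[C@H]2C(=O)OC
A3 | alternative 2 | [(1S,2S,3R,4R)-3,4-bis(4-benzyloxy-3-methoxyphenyl)cyclobutane-1,2-diyl]dimethanol (all-trans) | OC[C@@H]1[C@@H](CO)[C@H](c2ccc(OCc3ccccc3)c(OC)c2)[C@H]1c4ccc(OCc5ccccc5)c(OC)c4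
A4 | alternative 2 | (−)-pinoresinol dibenzyl ether | COc1cc(ccc1OCc2ccccc2)[C@@H]3OC[C@@H]4[C@H]3CO[C@H]4c5ccc(OCc6ccccc6)c(OC)c5
A5 | alternative 3 | (5S)-5-{[(1S,2R,5S)-2-isopropyl-5-methylcyclohexyl]oxy}furan-2(5H)-one | O=C1C=C[C@@H](O[C@H]2C[C@@H](C)CC[C@@H]2C(C)C)O1
A6 | alternative 3 | 2-[4-(allyloxy)-3-methoxyphenyl]-1,3-dithiane | C=CCOc1ccc(cc1OC)C2SCCCS2
A7 | alternative 3 | 4-(benzyloxy)-3-methoxybenzaldehyde | COc1cc(C=O)ccc1OCc2ccccc2
A8 | alternative 3 | trans,trans-3-[(4-benzyloxy-3-methoxyphenyl)(hydroxy)methyl]-4-{2-[4-(allyloxy)-3-methoxyphenyl]-1,3-dithian-2-yl}-5-{[(1S,2R,5S)-2-isopropyl-5-methylcyclohexyl]oxy}dihydrofuran-2(3H)-one (5S) | O=C1[C@@H]([C@@H](O)c2ccc(OCc3ccccc3)c(OC)c2)[C@H](C4(SCCCS4)c5ccc(OCC=C)c(OC)c5)[C@@H](O[C@H]6C[C@@H](C)CC[C@@H]6C(C)C)O1
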